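The route rests on disconnecting the C3 carbinol and the C4 ketone of ring C to the C3=C4 double bond of an enantioenriched flav-3-ene. One syn-dihydroxylation forms both C–O bonds, and because ring B on C2 covers one face of the alkene, O3 arrives trans to the aryl group, which fixes the (3R) centre of the target; the benzylic C4 carbinol is then oxidised alone. The precursor is (S)-7-benzyloxy-2-[3,4-bis(tert-butyldimethylsilyloxy)phenyl]-2H-chromene, made by copper-catalysed asymmetric propargylic etherification and gold-catalysed ring closure. The geranyl ether is attached only after the osmium step, since its alkenes would not survive it.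

Key step: step 5

Assumption: (R,R)-Ph-pybox is taken to be the ligand antipode that leads to the (S)-ether 7; should the first batch show the opposite sense, the equally available (S,S)-ligand is used and nothing else changes.

Remark: target, flavene 8 and diol 10 are stereochemically consistent and need no correction. Flavene 8 is (2S) and the target (2R) with the same spatial arrangement, because C3 outranks ring B only once it carries oxygen.

Step 1
Reactants: 1 3,4-dihydroxybenzaldehyde
Product: 2 3,4-bis(tert-butyldimethylsilyloxy)benzaldehyde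
Conditions: TBSCl (2.3 equiv), imidazole (4 equiv), DMF, 0 °C to rt
Reagents that add atoms: tert-butyldimethylsilyl chloride, CC(C)(C)[Si](C)(C)Cl
Why: Imidazole-promoted O-silylation of both phenols; the aldehyde does not react and no stereocentre is formed.

Step 2
Reactants: 2 3,4-bis(tert-butyldimethylsilyloxy)benzaldehyde; 3 ethynylmagnesium bromide
Product: 5 rac-1-[3,4-bis(tert-butyldimethylsilyloxy)phenyl]prop-2-yn-1-yl acetate, via bromomagnesium propargylic alkoxide 4 (not isolated)
Conditions: 3 (1.2 equiv), THF, 0 °C; then Ac2O (2 equiv), 0 °C to rt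
Reagents that add atoms: acetic anhydride, CC(=O)OC(C)=O
Why: Grignard 1,2-addition of the acetylide to the aldehyde followed by O-acylation of the magnesium alkoxide in the same flask; the carbinol carbon is left racemic on purpose because step 3 is enantioconvergent, and an acetate is preferred to a carbonate because it ionises less readily next to the electron-rich ring B.

Step 3
Reactants: 5 rac-1-[3,4-bis(tert-butyldimethylsilyloxy)phenyl]prop-2-yn-1-yl acetate; 6 3-benzyloxyphenol
Product: 7 (S)-1-benzyloxy-3-{1-[3,4-bis(tert-butyldimethylsilyloxy)phenyl]prop-2-yn-1-yloxy}benzene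
Conditions: (CuOTf)2·C6H6 (5 mol% Cu), (R,R)-Ph-pybox (10 mol%), 6 (1.5 equiv), iPr2NEt (1.2 equiv), MeOH, −20 °C
Reagents that add atoms: none
Why: Copper-catalysed asymmetric propargylic substitution (etherification of a 1-arylpropargylic ester by a phenol): monovalent copper ionises the acetate of either enantiomer of 5 at the metal-bound terminal alkyne to one common electrophile, and the chiral pybox ligand lets the phenoxide oxygen of 6 reach only one face of the former carbinol carbon, which sets the later C2 centre as (S).

Step 4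
Reactants: 7 (S)-1-benzyloxy-3-{1-[3,4-bis(tert-butyldimethylsilyloxy)phenyl]prop-2-yn-1-yloxy}benzene
Product: 8 (2S)-7-benzyloxy-2-[3,4-bis(tert-butyldimethylsilyloxy)phenyl]-2H-chromene
Conditions: Ph3PAuNTf2 (3 mol%), CH2Cl2, rt
Reagents that add atoms: none
Why: Gold-catalysed intramolecular alkyne hydroarylation: the cationic monovalent gold complex activates the terminal alkyne for 6-endo-dig attack by the ring A carbon para to the benzyloxy group (the less hindered of the two activated ortho positions) and protodeauration releases the 2H-chromene; the C2–O bond and the C2 centre take no part, so the configuration is kept.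

Step 5
Reactants: 8 (2S)-7-benzyloxy-2-[3,4-bis(tert-butyldimethylsilyloxy)phenyl]-2H-chromene
Product: 10 (2R,3S,4S)-7-benzyloxy-2-[3,4-bis(tert-butyldimethylsilyloxy)phenyl]chromane-3,4-diol, via cyclic osmate ester 9 (not isolated)
Conditions: OsO4 (2 mol%), NMO (1.5 equiv), acetone–H2O 10:1, 0 °C to rt; Na2SO3 quench
Reagents that add atoms: osmium tetroxide, O=[Os](=O)(=O)=O (carries both oxygens, catalytic); N-methylmorpholine N-oxide, C[N+]1([O-])CCOCC1; water, O
Why: OsO4 adds to the C3=C4 double bond by a concerted, suprafacial [3+2] cycloaddition to give the cyclic osmate ester 9, which water hydrolyses to diol 10 while NMO returns hexavalent osmium to the octavalent state. The closest known reaction type is the OsO4 dihydroxylation of flav-3-enes, which gives 2,3-trans-3,4-cis-flavan-3,4-diols. No ring of the product is closed; the five-membered osmate ring of 9 forms by the [3+2] cycloaddition and is opened again by hydrolysis. C3 and C4 are both controlled by the existing C2 centre: ring B on C2 hangs over one face of ring C, the reagent comes from the other face, so O3 ends up trans to ring B (3S) and, because the addition is syn, O4 is cis to O3 (4S). The step needs diastereofacial selectivity only, which ring B secures, and chemoselectivity is no issue because C3=C4 is the sole alkene as long as O7 carries benzyl and not geranyl.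

Step 6
Reactants: 10 (2R,3S,4S)-7-benzyloxy-2-[3,4-bis(tert-butyldimethylsilyloxy)phenyl]chromane-3,4-diol
Product: 11 (2R,3R)-7-benzyloxy-2-[3,4-bis(tert-butyldimethylsilyloxy)phenyl]-3-hydroxychroman-4-one
Conditions: DDQ (1.3 equiv), NaHCO3 (solid), dioxane, rt
Reagents that add atoms: none
Why: Benzylic alcohol dehydrogenation by DDQ (hydride abstraction): only the C4–H is benzylic to ring A and backed by O1 (ortho) and the 7-benzyloxy group (para), so the C4 carbinol alone becomes the ketone, while the non-benzylic C3 carbinol and the C2 and C3 centres stay as they are.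

Step 7
Reactants: 11 (2R,3R)-7-benzyloxy-2-[3,4-bis(tert-butyldimethylsilyloxy)phenyl]-3-hydroxychroman-4-one
Product: 12 (2R,3R)-2-[3,4-bis(tert-butyldimethylsilyloxy)phenyl]-3,7-dihydroxychroman-4-one
Conditions: H2 (1 atm), 10% Pd/C, EtOAc, rt
Reagents that add atoms: none
Why: Catalytic hydrogenolysis of the aryl benzyl ether; the electron-rich aryl ketone, the cyclic C2–O1 bond and the silyl ethers react much more slowly under these mild neutral conditions, and no stereocentre is touched.

Step 8
Reactants: 12 (2R,3R)-2-[3,4-bis(tert-butyldimethylsilyloxy)phenyl]-3,7-dihydroxychroman-4-one; 13 geraniol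
Product: 14 (2R,3R)-2-[3,4-bis(tert-butyldimethylsilyloxy)phenyl]-7-[(2E)-3,7-dimethylocta-2,6-dienyloxy]-3-hydroxychroman-4-one
Conditions: PPh3 (1.3 equiv), DIAD (1.3 equiv), 13 (1.2 equiv), THF, 0 °C to rt
Reagents that add atoms: none
Why: Mitsunobu etherification: the 7-OH is a vinylogous acid (para to the C4 carbonyl) and serves as the pronucleophile, while primary allylic geraniol is activated far faster than the hindered secondary C3 hydroxyl, so O7 is geranylated by SN2 with the E alkene kept; the neutral medium avoids the base-induced ring opening that would scramble C2 and spares the aryl silyl ethers.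

Step 9
Reactants: 14 (2R,3R)-2-[3,4-bis(tert-butyldimethylsilyloxy)phenyl]-7-[(2E)-3,7-dimethylocta-2,6-dienyloxy]-3-hydroxychroman-4-one
Product: 15 (2R,3R)-2-(3,4-dihydroxyphenyl)-7-[(2E)-3,7-dimethylocta-2,6-dienyloxy]-3-hydroxychroman-4-one
Conditions: TBAF (2.5 equiv), AcOH (2.5 equiv), THF, 0 °C
Reagents that add atoms: none
Why: Fluoride-induced cleavage of the two aryl silyl ethers; buffering with acetic acid keeps phenoxide and enolate formation down, so the C2 and C3 centres of the dihydroflavonol and the geranyl ether are preserved.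

Compound list

1 | 3,4-dihydroxybenzaldehyde | O=Cc1ccc(O)c(O)c1 | starting material
2 | 3,4-bis(tert-butyldimethylsilyloxy)benzaldehyde | O=Cc1ccc(O[Si](C)(C)C(C)(C)C)c(O[Si](C)(C)C(C)(C)C)c1 | intermediate
3 | ethynylmagnesium bromide | C#C[Mg]Br | starting material
4 | bromomagnesium 1-[3,4-bis(tert-butyldimethylsilyloxy)phenyl]prop-2-yn-1-olate, racemic, formed in the flask | C#CC(O[Mg]Br)c1ccc(O[Si](C)(C)C(C)(C)C)c(O[Si](C)(C)C(C)(C)C)c1 | intermediate
5 | rac-1-[3,4-bis(tert-butyldimethylsilyloxy)phenyl]prop-2-yn-1-yl acetate | C#CC(OC(C)=O)c1ccc(O[Si](C)(C)C(C)(C)C)c(O[Si](C)(C)C(C)(C)C)c1 | intermediate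
6 | 3-benzyloxyphenol | Oc1cccc(OCc2ccccc2)c1 | starting material
7 | (S)-1-benzyloxy-3-{1-[3,4-bis(tert-butyldimethylsilyloxy)phenyl]prop-2-yn-1-yloxy}benzene | c1ccccc1COc1cccc(c1)O[C@H](c1ccc(O[Si](C)(C)C(C)(C)C)c(O[Si](C)(C)C(C)(C)C)c1)C#C | intermediate
8 | (2S)-7-benzyloxy-2-[3,4-bis(tert-butyldimethylsilyloxy)phenyl]-2H-chromene | c1ccccc1COc1ccc2c(c1)O[C@H](c1ccc(O[Si](C)(C)C(C)(C)C)c(O[Si](C)(C)C(C)(C)C)c1)C=C2 | intermediate
9 | cyclic osmate ester of 8: dioxo glycolate of hexavalent osmium bridging O3 and O4 on the face opposite ring B, formed in the flask | c1ccccc1COc1ccc2c(c1)O[C@H](c1ccc(O[Si](C)(C)C(C)(C)C)c(O[Si](C)(C)C(C)(C)C)c1)[C@H]3O[Os](=O)(=O)O[C@@H]23 | intermediate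
10 | (2R,3S,4S)-7-benzyloxy-2-[3,4-bis(tert-butyldimethylsilyloxy)phenyl]chromane-3,4-diol (2,3-trans-3,4-cis) | c1ccccc1COc1ccc2c(c1)O[C@H](c1ccc(O[Si](C)(C)C(C)(C)C)c(O[Si](C)(C)C(C)(C)C)c1)[C@@H](O)[C@H]2O | intermediate
11 | (2R,3R)-7-benzyloxy-2-[3,4-bis(tert-butyldimethylsilyloxy)phenyl]-3-hydroxychroman-4-one | c1ccccc1COc1ccc2c(c1)O[C@H](c1ccc(O[Si](C)(C)C(C)(C)C)c(O[Si](C)(C)C(C)(C)C)c1)[C@@H](O)C2=O | intermediate
12 | (2R,3R)-2-[3,4-bis(tert-butyldimethylsilyloxy)phenyl]-3,7-dihydroxychroman-4-one | Oc1ccc2c(c1)O[C@H](c1ccc(O[Si](C)(C)C(C)(C)C)c(O[Si](C)(C)C(C)(C)C)c1)[C@@H](O)C2=O | intermediate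
13 | geraniol, (2E)-3,7-dimethylocta-2,6-dien-1-ol | CC(C)=CCC/C(C)=C/CO | starting material
14 | (2R,3R)-2-[3,4-bis(tert-butyldimethylsilyloxy)phenyl]-7-[(2E)-3,7-dimethylocta-2,6-dienyloxy]-3-hydroxychroman-4-one | CC(C)=CCC/C(C)=C/COc1ccc2c(c1)O[C@H](c1ccc(O[Si](C)(C)C(C)(C)C)c(O[Si](C)(C)C(C)(C)C)c1)[C@@H](O)C2=O | intermediate
15 | (2R,3R)-2-(3,4-dihydroxyphenyl)-7-[(2E)-3,7-dimethylocta-2,6-dienyloxy]-3-hydroxychroman-4-one | CC(C)=CCC/C(C)=C/COc1ccc2c(c1)O[C@H](c1ccc(O)c(O)c1)[C@@H](O)C2=O | target

Total step count: 9 steps.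
Longest linear sequence: 9 steps, from 1 to 15; compounds 3, 6 and 13 are bought and enter directly.

Steps most likely to fail

Step 3. The electron-rich ring of 6 may be propargylated at carbon in competition with O-alkylation, and uncatalysed ionisation of the electron-rich benzylic acetate may feed a racemic background reaction, so conversion to the ether and its enantiomeric purity could both suffer. The fallback sets out from 5 and returns at 7. Immobilised Candida antarctica lipase B in phosphate buffer–MTBE is expected to hydrolyse the (R)-acetate preferentially (aryl as the large group in the usual empirical model for secondary alcohols). Stopped near half conversion, this should give (R)-1-[3,4-bis(tert-butyldimethylsilyloxy)phenyl]prop-2-yn-1-ol F1, which is separated from the unreacted (S)-acetate. A Mitsunobu reaction of F1 with 6 (PPh3, DIAD, toluene, −20 °C) should then give 7 by SN2 inversion. The stereocentre then comes from an enzymatic kinetic resolution, and the Mitsunobu mechanism enforces O-alkylation.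

Step 4. The ring may close at the ring A carbon flanked by both oxygens instead of the one para to the benzyloxy group (poor regioselectivity), or the Lewis-acidic catalyst may ionise the benzylic C2–O bond and erode the enantiomeric purity. The fallback sets out from 5 and returns at 8.
- Commercial 4-benzyloxy-2-hydroxybenzaldehyde is methylenated by a Wittig reaction (Ph3PCH3Br, KOtBu, THF) to 5-benzyloxy-2-vinylphenol F2.
- The copper-catalysed etherification of step 3, run with F2 in place of 6, should give (S)-4-benzyloxy-2-{1-[3,4-bis(tert-butyldimethylsilyloxy)phenyl]prop-2-yn-1-yloxy}-1-vinylbenzene F3.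
- Semihydrogenation of the terminal alkyne (H2, Lindlar catalyst Pd/CaCO3 poisoned with Pb(OAc)2, quinoline, EtOAc) should give (S)-4-benzyloxy-2-{1-[3,4-bis(tert-butyldimethylsilyloxy)phenyl]prop-2-en-1-yloxy}-1-vinylbenzene F4.
- Ring-closing metathesis of the two vinyl groups with the second-generation Grubbs catalyst RuCl2(=CHPh)(PCy3)(H2IMes) in CH2Cl2 should close ring C with loss of ethylene.

The C4–C4a bond is then present from the start, so the regiochemistry is fixed and no Lewis acid meets the C2–O bond.

Step 6. Hydride abstraction from the pseudo-equatorial C4–H of the 3,4-cis diol may be slow, which leaves room for acid-induced ionisation of the axial C4 hydroxyl and self-condensation. The fallback sets out from 8 and returns at 11, so the labile diol is not handled. Epoxidation of 8 with dimethyldioxirane in acetone at −20 °C should take place on the face opposite ring B and give (2R,3S,4S)-7-benzyloxy-2-[3,4-bis(tert-butyldimethylsilyloxy)phenyl]-3,4-epoxychromane F5. In DMSO with a trace of camphorsulfonic acid the epoxide should open at the benzylic C4 to the 3-hydroxy-4-(dimethylsulfonio-oxy)chromane cation F6. Et3N then collapses F6 to the C4 ketone with loss of dimethyl sulfide (Kornblum-type oxidation of an epoxide). The ketone then arises without any alcohol dehydrogenation, and C3 keeps the oxygen delivered trans to ring B.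

Further compounds

F1 | step 3 | (R)-1-[3,4-bis(tert-butyldimethylsilyloxy)phenyl]prop-2-yn-1-ol | O[C@@H](c1ccc(O[Si](C)(C)C(C)(C)C)c(O[Si](C)(C)C(C)(C)C)c1)C#C
F2 | step 4 | 5-benzyloxy-2-vinylphenol | C=Cc1ccc(OCc2ccccc2)cc1O
F3 | step 4 | (S)-4-benzyloxy-2-{1-[3,4-bis(tert-butyldimethylsilyloxy)phenyl]prop-2-yn-1-yloxy}-1-vinylbenzene | C=Cc1ccc(OCc2ccccc2)cc1O[C@H](c1ccc(O[Si](C)(C)C(C)(C)C)c(O[Si](C)(C)C(C)(C)C)c1)C#C
F4 | step 4 | (S)-4-benzyloxy-2-{1-[3,4-bis(tert-butyldimethylsilyloxy)phenyl]prop-2-en-1-yloxy}-1-vinylbenzene | C=Cc1ccc(OCc2ccccc2)cc1O[C@H](c1ccc(O[Si](C)(C)C(C)(C)C)c(O[Si](C)(C)C(C)(C)C)c1)C=C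
F5 | step 6 | (2R,3S,4S)-7-benzyloxy-2-[3,4-bis(tert-butyldimethylsilyloxy)phenyl]-3,4-epoxychromane, oxirane oxygen trans to ring B | c1ccccc1COc1ccc2c(c1)O[C@H](c1ccc(O[Si](C)(C)C(C)(C)C)c(O[Si](C)(C)C(C)(C)C)c1)[C@H]3O[C@@H]23
F6 | step 6 | 7-benzyloxy-2-[3,4-bis(tert-butyldimethylsilyloxy)phenyl]-4-(dimethylsulfonio-oxy)chroman-3-ol cation, drawn as the trans-opening product, C4 configuration immaterial | c1ccccc1COc1ccc2c(c1)O[C@H](c1ccc(O[Si](C)(C)C(C)(C)C)c(O[Si](C)(C)C(C)(C)C)c1)[C@@H](O)[C@@H]2O[S+](C)C
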